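Percentage points per hour are what the north-west flask offers me, and the next run hangs on them. It is the very flask asked about, followed so far, and it shows the target but not the starting material.

- north-west: starting material 47 mM; gas phase 6.9 mM (held); protic impurity 14.1 mM; the very flask that is asked about, followed so far
- flask: starting material 47 mM; gas phase 6.9 mM (held); protic impurity 14.1 mM; time 40 h

north-west run (percent of the starting material charged): time / h: target / % = 0.500: 1.0; 1.00: 3.7; 1.33: 5.1; 2.00: 8.0; 2.50: 9.5; 3.00: 11.6

(each reading ± 0.5 percentage points)

- the earlier runs were read with a standard deviation of 0.5 percentage points
- at the start none of the gas phase is in solution

- the target standing at 40 h, as a percentage of the starting material charged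
- the change that raises the amount of target at 40 h, in percent of the starting material charged most ("none" if none brings more than 2 percentage points) (delta / theta / none)
- amount of target at 40 h, in percent of the starting material charged, after delta

- delta: doubling the transfer coefficient of the gas phase, all else as stated
- theta: doubling the saturation concentration of gas phase, all else as stated

Between the readings at 1.00 h and 3.00 h the target gains 0.0395 h⁻¹ of the charge, and I keep this as k_P, the target slope: the share of the charge turned into target per hour, a reading that carries the scatter of the readings and is no rate constant, since c(starting material) over this stretch is not in these readings. For a starting material lost first-order with total constant K and a target that stays, the end yield is near k_P/K, the share of the loss that goes to target. My upper estimate is the case K = k_P, which gives 79.4% at 40 h. K itself is not in these readings, so I commit to no figure below that estimate. The forecast does commit, to 68% (range 55% to 84%), lower than my estimate, with the words “destroying material, so I expect a cap near 70%”; it picks theta and gives 68.5% after delta. I would run theta, since doubling the saturation should raise k_P if target formation follows the dissolved gas, and I would sample c(starting material) early to get K.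

The flask gives 31.0% at 40 h, and 34.6% after delta, a gain of 3.6 percentage points against 11 points for theta, so the best change is theta.

    2 dissolved gas → self-condensation product (k = 1.10 M⁻¹ min⁻¹)
    starting material + target → side product B (k = 0.0390 M⁻¹ min⁻¹)
    starting material + dissolved gas → target (k = 0.240 M⁻¹ min⁻¹)
    starting material + protic impurity → quenched substrate (k = 0.0220 M⁻¹ min⁻¹)
    gas phase ⇌ dissolved gas, rate k5*(csat - [dissolved gas]) (kL = 0.0260 min⁻¹)
    starting material → side product A (k = 7.20 × 10⁻⁴ min⁻¹)

In this flask 0.232% of the starting material stands at 40.0 h, so K, taken as an average over the run and no constant of the flask, is 0.152 h⁻¹, and k_P/K is 26.0%. With the step starting material + target → side product B taken away, the flask stands at 50.7% instead of 31.0%, the largest single effect but not the whole shortfall. In the neighbour flask with 56 mM of protic impurity, 0.0503% of the starting material stands at 40.0 h, so its average K is 0.190 h⁻¹; with k_P held, k_P/K falls to 20.8%, and that neighbour flask gives 25.3%.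

(The earlier runs and the new flask stem from a simulated flask with made-up constants, and the scatter is random.)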